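The green run, with 0.075 M of X against 0.050 M in teal at the same loading, looked like a faster copy of teal. Teal is the flask asked about, followed so far.

in all of them: D 0.008 mol%

| run | X | remark | time |
|---|---|---|---|
| teal | 0.050 M | the very flask that is asked about, followed so far |  |
| green | 0.075 M | run made earlier |  |
| flask | 0.050 M |  | 2.5 h |

| run | time / min | Q / % |
|---|---|---|
| teal | 8.00 | 4.8 |
| teal | 12.0 | 6.3 |
| teal | 20.0 | 8.9 |
| teal | 30.0 | 11.8 |
| teal | 50.0 | 13.2 |
| teal | 90.0 | 15.1 |
| green | 1.33 | 1.1 |
| green | 4.00 | 2.9 |
| green | 8.00 | 5.9 |
| green | 12.0 | 7.6 |
| green | 15.0 | 9.7 |
| green | 20.0 | 10.4 |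

(each reading ± 0.5 percentage points)

- alpha: change nothing and wait 2.5 h more
- delta: at 2.5 h take out 90% of the Q then present, then wait 2.5 h
- eta: at 2.5 h add D, 100% of the amount charged, then wait 2.5 h
- beta: at 2.5 h add X, 50.0% of the amount charged, then wait 2.5 h

- removed Q is counted in
- additions bring no volume worth counting

1. Q, in percent of the X first charged, at 2.5 h
2. the remedy with the largest gain of Q, or "none" below 2 percentage points (alpha / delta / eta / beta / none)
3. Q present, with what was taken out counted in, in percent of the X first charged, after alpha
4. Q present, with what was taken out counted in, in percent of the X first charged, after eta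

I compared two rates in teal first. The early rise of Q beat the rise from 50.0 min to 90.0 min by a factor of about 12.6, yet X had fallen just to 84.9% of its charge, so the loss of X did not explain the slowing. I weighed two brakes: a back reaction that grew until it matched the forward one, or D dying. Taken as first-order, both give a gap below a stall level that shrinks exponentially. I took the last reading, 15.1%, as that stall level and read the closing time (the relaxation time), the time in which the gap falls by a factor e:

closing time = 20.0 min / ln(stall / (stall − 8.9%)) = 22.5 min

But which brake was it? Green holds 1.50 times the X and, at the same loading, the same factor in D concentration. Dying D, with the closing time unchanged, put green at 13.3% at 20.0 min. A back reaction, with the same stall and a shorter closing time, put it at 11.1%. Green read 10.4%, nearer the second, though D saturated by X remained a doubt.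

So I committed to the back reaction. The flask at 2.5 h is 6.67 closing times in, which by this reckoning leaves Q a gap of 0.019 percentage points below the stall. With q the stall share of the X and Q in the flask, waiting adds that gap, and eta, with twice the D, shortens the closing time but keeps q. The other two move the stall:

delta gain = 90% · q · (1 − q) = 12 points

beta gain = 50.0% · q = 7.5 points

I chose delta. The forecast gave 15.5%, 15.6% after alpha and 15.7% after eta, and chose delta: “Waiting or adding D gains nothing.” Its stall stood above mine, with the same choice.

The flask gave 14.8%, then 14.9% after alpha and 14.9% after eta. The best remedy was delta, gaining 11 points against 7.4 points for beta.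

    X + D ⇌ E (K = 5.40 M⁻¹, k = 2230 M⁻¹ s⁻¹)
    E ⇌ D + Q (K = 0.0323 M, k = 7.04 s⁻¹)

The forecast stood within its margins, with the right remedy. With the other amounts and the time held, the answer to "now" moves by 5 points at 0.0012 mol% of D. A neighbour flask ran with 0.002 mol% of D, and the bound form E held 19.1% of the neighbour's catalyst at 150 min, against 18.7% in the flask. The closing time from teal, stretched by a factor 4.00, becomes 89.9 min, so at 2.5 h the neighbour should stand short of the stall:

Q = stall · (1 − e^(−time / closing time)) = 12.3%

The neighbour gave 12.4%.

Readings and results are calculated for an exercise, and the scatter is random.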